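**Plan**
- Cuts: (a) the N–CH3 bond, the carbamate and three benzyl groups (last step); (b) C6 (ring A)–C2'' (piperidine); (c) C2 (ring C)–C1' (ring B).
- Forward: the A/C bicycle is bought as a chromone. Ring B is joined to C2 by conjugate addition, and the intact piperidine ring is joined to C6 last. No ring has to be built.
- Enabling feature: C6 lies between the oxygens on C5 and C7 and para to O1, so it is the enol-type carbon of a phloroglucinol ring. C2'' is alpha to N, so the bond is a Mannich pair in its natural polarity (arene plus cyclic iminium ion).
- C6 is told apart from C8 by the 5-OH. Its hydrogen bond to the C4 carbonyl keeps it free when O7 is benzylated, and C6 is its only open ortho carbon (the other is C4a).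
- Stereochemistry: C2 (S) comes from a chiral rhodium catalyst and C2'' (S) from the chiral counteranion of the iminium ion. The two centers are set independently, so a minor epimer is a separable diastereomer.
- Both centers are labile (retro-oxa-Michael at C2, retro-Mannich at C2''). No base is therefore used after step 2, and N stays a carbamate until the last step.

Key step: step 3

Assumption: the sense of induction written for the two chiral catalysts (steps 2 and 3) follows the usual models; should either give the opposite configuration, the enantiomeric ligand or acid is used.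

**Step 1**
Reactants: 1 5,7-dihydroxychromone
Product: 2 7-benzyloxy-5-hydroxychromone
Conditions: BnBr (1.05 equiv), K2CO3 (1.1 equiv), acetone, reflux
Reagents that add atoms: benzyl bromide, BrCc1ccccc1
Why: Williamson ether synthesis in which only the acidic, unchelated 7-OH is alkylated, because the 5-OH is tied up in a hydrogen bond to the C4 carbonyl group; no stereocenter is formed.

**Step 2**
Reactants: 2 7-benzyloxy-5-hydroxychromone; 3 4-(benzyloxy)phenylboronic acid
Product: 4 (2S)-7-benzyloxy-2-(4-benzyloxyphenyl)-5-hydroxychroman-4-one
Conditions: [Rh(OH)(cod)]2 (1.5 mol %), (S)-MeO-F12-BIPHEP (3.3 mol %), 3 (1.5 equiv), toluene–H2O (10:1), rt; recrystallisation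
Reagents that add atoms: none
Why: Rhodium-catalysed asymmetric 1,4-addition of an arylboronic acid to a chromone (Hayashi–Miyaura reaction), a known route to flavanones, in which the chiral bisphosphine on the aryl-rhodium species selects the face of the C2=C3 bond and sets C2 as S, while quick protonation of the rhodium enolate by water forestalls ring opening to the chalcone.

**Step 3**
Reactants: 4 (2S)-7-benzyloxy-2-(4-benzyloxyphenyl)-5-hydroxychroman-4-one; 5 benzyl 3,4-dihydropyridine-1(2H)-carboxylate
Product: 7 benzyl (2S)-2-[(2S)-7-benzyloxy-2-(4-benzyloxyphenyl)-5-hydroxy-4-oxochroman-6-yl]piperidine-1-carboxylate, via N-acyliminium ion 6 (not isolated)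
Conditions: (R)-3,3'-bis(2,4,6-triisopropylphenyl)-BINOL N-triflylphosphoramide (10 mol %), 4 Å MS, toluene–CH2Cl2 (4:1), −20 °C, 5 (1.2 equiv) added over 8 h by syringe pump
Reagents that add atoms: none
Why: Proposed new method: the chiral acid protonates enecarbamate 5 at C3 to give the cyclic N-acyliminium ion 6 as a contact ion pair whose phosphoramidate anion also accepts a (bifurcated) hydrogen bond from the 5-OH of 4, so that C6 attacks C2 of 6 inside the chiral pocket and the anion then takes H-6 from the Wheland intermediate, which restores the phenol and the acid (an intermolecular aza-Friedel–Crafts or phenolic Mannich reaction in which no ring is closed). The closest known reaction types are the chiral-phosphoric-acid-catalysed aza-Friedel–Crafts reaction of indoles with enecarbamates, the OH-directed ortho aza-Friedel–Crafts reaction of phenols and naphthols with N-acyl imines, and the counteranion-directed addition of enol silanes to cyclic aliphatic N-acyliminium ions; what has not been shown is a phenol as the partner of a tertiary, purely aliphatic cyclic N-acyliminium ion. The new stereocenter C2'' is set as S by the chiral anion alone, since C2 of the flavanone is too remote to bias either face, and because 4 is a single enantiomer the minor C2'' epimer is a diastereomer that chromatography or crystallisation should remove. The step needs C6 over C8, C over O and single over double substitution: C6 is the only free position ortho to the only free phenol, phenolic Mannich-type reactions go ortho to the free OH, an O5-bound N,O-acetal would form reversibly and can collapse only to C6 (as in the O-to-C glycoside rearrangement of chelated phloroacetophenones), and C8 lies para to the anchor and outside the ion pair. Slow addition of 5 keeps the enecarbamate from adding to its own iminium ion, and the carbamate product, unlike a free benzylic amine, cannot revert by a retro-Mannich path, so the configuration once set should hold.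

**Step 4**
Reactants: 7 benzyl (2S)-2-[(2S)-7-benzyloxy-2-(4-benzyloxyphenyl)-5-hydroxy-4-oxochroman-6-yl]piperidine-1-carboxylate
Product: 10 (2S)-5,7-dihydroxy-2-(4-hydroxyphenyl)-6-[(2S)-1-methylpiperidin-2-yl]chroman-4-one, via secondary amine 8 (not isolated), via N-methyl amine 9 (not isolated)
Conditions: H2 (1 atm), 10% Pd/C, 37% aq. HCHO (1.1 equiv), MeOH–EtOAc, rt; then AcOH (2 equiv), H2 (1 atm), rt; work-up at pH 6–7
Reagents that add atoms: formaldehyde, C=O
Why: Hydrogenolysis of the Cbz group (with loss of CO2) frees amine 8, reductive amination with formaldehyde over Pd/H2 gives 9 while the amine still retards cleavage of the aryl benzyl ethers, and acetic acid then lifts this retardation so that both ethers are hydrogenolysed; the mild, base-free conditions should leave the chelated ketone, the C2–O1 bond and both stereocenters untouched.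

**Compound list**
1 | 5,7-dihydroxychromone (5,7-dihydroxy-4H-chromen-4-one) | O=c1ccoc2cc(O)cc(O)c12 | starting material
2 | 7-benzyloxy-5-hydroxychromone | O=c1ccoc2cc(OCc3ccccc3)cc(O)c12 | intermediate
3 | 4-(benzyloxy)phenylboronic acid | OB(O)c1ccc(OCc2ccccc2)cc1 | starting material
4 | (2S)-7-benzyloxy-2-(4-benzyloxyphenyl)-5-hydroxychroman-4-one ((S)-naringenin 7,4'-dibenzyl ether) | c1c(OCc3ccccc3)cc2c(c1O)C(=O)C[C@@H](c1ccc(OCc3ccccc3)cc1)O2 | intermediate
5 | benzyl 3,4-dihydropyridine-1(2H)-carboxylate (N-Cbz enecarbamate) | O=C(OCc1ccccc1)N1CCCC=C1 | starting material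
6 | 1-(benzyloxycarbonyl)-2,3,4,5-tetrahydropyridinium ion (ion pair with the catalyst anion; not isolated) | O=C(OCc1ccccc1)[N+]1=CCCCC1 | intermediate
7 | benzyl (2S)-2-[(2S)-7-benzyloxy-2-(4-benzyloxyphenyl)-5-hydroxy-4-oxochroman-6-yl]piperidine-1-carboxylate | O=C(OCc1ccccc1)N1CCCC[C@H]1c1c(OCc3ccccc3)cc2c(c1O)C(=O)C[C@@H](c1ccc(OCc3ccccc3)cc1)O2 | intermediate
8 | (2S)-7-benzyloxy-2-(4-benzyloxyphenyl)-5-hydroxy-6-[(2S)-piperidin-2-yl]chroman-4-one (not isolated) | N1CCCC[C@H]1c1c(OCc3ccccc3)cc2c(c1O)C(=O)C[C@@H](c1ccc(OCc3ccccc3)cc1)O2 | intermediate
9 | (2S)-7-benzyloxy-2-(4-benzyloxyphenyl)-5-hydroxy-6-[(2S)-1-methylpiperidin-2-yl]chroman-4-one (not isolated) | CN1CCCC[C@H]1c1c(OCc3ccccc3)cc2c(c1O)C(=O)C[C@@H](c1ccc(OCc3ccccc3)cc1)O2 | intermediate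
10 | (2S)-5,7-dihydroxy-2-(4-hydroxyphenyl)-6-[(2S)-1-methylpiperidin-2-yl]chroman-4-one (CNP0146489.1) | CN1CCCC[C@H]1c1c(O)cc2c(c1O)C(=O)C[C@@H](c1ccc(O)cc1)O2 | target

Total step count: 4. Longest linear sequence: 4 (steps 1 to 4).

**Steps most likely to fail**

1. Step 3 (bears the label "Proposed new method:").
   - Risk: weak facial discrimination within the ion pair, competing attack through C8, or self-condensation of the enecarbamate outrunning the arene.
   - Fallback (known chemistry; sets out from 4 and comes back at 8): 4 is iodinated ortho to its free 5-OH with BnMe3N·ICl2 and CaCO3 in CH2Cl2–MeOH to give the 6-iodoflavanone F1.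
   - Commercial N-Boc-piperidine is lithiated (s-BuLi, TMEDA, Et2O, −78 °C). Catalytic dynamic resolution with a chiral diamino-alkoxide ligand converts it into (R)-N-Boc-2-lithiopiperidine F2.
   - ZnCl2 turns F2 into the configurationally stable zinc reagent F3. F3 is used in excess because of the free phenol.
   - A stereoretentive Negishi coupling of F3 with F1 (Pd(OAc)2, t-Bu3P·HBF4, rt) gives the N-Boc-piperidinyl flavanone F4.
   - The Boc group is removed with TMSOTf and 2,6-lutidine in CH2Cl2 at 0 °C, then MeOH, to give 8. Isolated 8 is taken through the conditions of step 4.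

2. Step 2.
   - Risk: ring opening of the rhodium enolate to the chalcone with erosion of optical purity, or sluggish insertion into the electron-rich chromone.
   - Fallback (sets out from 2 and 3 and comes back at 4): the conjugate addition is run without asymmetric induction (Pd(OCOCF3)2, 2,2'-bipyridine, aqueous MeOH, 60 °C) to give the racemic flavanone F5.
   - F5 is resolved by preparative SFC on a polysaccharide chiral phase into 4 and its (R)-enantiomer F6. F6 is racemised with catalytic DBU in toluene and recycled.

3. Step 4.
   - Risk: premature loss of the benzyl ethers followed by attack of formaldehyde at C8 of the freed phloroglucinol ring. Further risks are poisoning of the catalyst by the amine, and hydrogenolytic opening at the benzylic C2''–N or C2–O1 bond.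
   - Fallback (sets out from 7 and comes back at 10, without any hydrogen gas and with every stage isolated): the Cbz group alone is cleaved with Pd(OAc)2, Et3SiH and Et3N in CH2Cl2, then MeOH, to give isolated 8.
   - Reductive amination with HCHO and NaBH(OAc)3 in 1,2-dichloroethane gives isolated 9 while O7 and O4' are still benzylated.
   - Both benzyl ethers are then removed with BCl3 and pentamethylbenzene in CH2Cl2 at −78 °C to give 10.
   - No compound outside the list is made (F0).

**Further compounds**
F1 | step 3 | (2S)-7-benzyloxy-2-(4-benzyloxyphenyl)-5-hydroxy-6-iodochroman-4-one | Ic1c(OCc3ccccc3)cc2c(c1O)C(=O)C[C@@H](c1ccc(OCc3ccccc3)cc1)O2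
F2 | step 3 | (R)-N-Boc-2-lithiopiperidine | CC(C)(C)OC(=O)N1CCCC[C@H]1[Li]
F3 | step 3 | (R)-(N-Boc-piperidin-2-yl)zinc chloride | CC(C)(C)OC(=O)N1CCCC[C@H]1[Zn]Cl
F4 | step 3 | tert-butyl (2S)-2-[(2S)-7-benzyloxy-2-(4-benzyloxyphenyl)-5-hydroxy-4-oxochroman-6-yl]piperidine-1-carboxylate | CC(C)(C)OC(=O)N1CCCC[C@H]1c1c(OCc3ccccc3)cc2c(c1O)C(=O)C[C@@H](c1ccc(OCc3ccccc3)cc1)O2
F5 | step 2 | racemic 7-benzyloxy-2-(4-benzyloxyphenyl)-5-hydroxychroman-4-one | c1c(OCc3ccccc3)cc2c(c1O)C(=O)CC(c1ccc(OCc3ccccc3)cc1)O2
F6 | step 2 | (2R)-7-benzyloxy-2-(4-benzyloxyphenyl)-5-hydroxychroman-4-one | c1c(OCc3ccccc3)cc2c(c1O)C(=O)C[C@H](c1ccc(OCc3ccccc3)cc1)O2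
F0 | step 4 | none | none
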